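## Structural features

The target is a dimer of two identical 2,2-dimethylchroman units (a benzene ring fused to a dihydropyran ring, O1–C2–C3–C4–C4a…C8a), joined through C6 and C6' by one sp3 methine that also carries a 5-methylhexyl chain. Each benzene ring is hexasubstituted in a phloroglucinol pattern: oxygen on C8a (the pyran O1), C5 and C7 (free phenols), and carbon on C4a, C6 (the bridge) and C8, where an (R)-2-methylbutanoyl group sits between the pyran oxygen and the C7 hydroxyl. The only stereocentres are the two ketone α-carbons, both R; they lie on different halves, so no two stereocentres are adjacent, and the bridging methine is not stereogenic because its two aryl groups are identical. The fragile elements are these enolisable α-carbons, the electron-rich, oxidation-prone trioxygenated rings, and the doubly benzylic methine, which strong acids can cleave by a retro-Friedel–Crafts path. The real difficulty is the regiocontrolled construction of two fully substituted arenes that crowd four ortho oxygen functions around one methine, with each acyl group next to the ring oxygen and not next to C4a. The key step exploits the fact that each benzene ring divides into three two-carbon units, C8–C8a, C4a–C5 and C6–C7, each an alkyne with exactly one oxygen-bearing carbon (C8a, C5, C7), and that the first two units are already linked through O1–C2–C3–C4 of the pyran ring.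

## Logic of the disconnections

26 to 25. The four phenolic O–H bonds are traced back to O–Si bonds. The air-sensitive polyphenol then appears only in the last step, and the silyl ethers are exactly what the ring-forming step delivers, so no separate protection is needed. The forward step must remove four hindered aryl silyl ethers without enolising the two ketone α-carbons.

25 to 11 and two molecules of 23 (by way of 24). In each benzene ring the bonds C4a–C8a, C5–C6 and C7–C8 are cut, six C–C bonds in all, which opens both benzene and both pyran rings. The cut falls there because every remaining two-carbon unit is an alkyne with one oxygen substituent, and C8–C8a and C4a–C5 stay tied together by O1–C2–C3–C4. A tetracyclic, doubly hexasubstituted core is reduced to one symmetric skipped diyne and two copies of an acyclic diyne that carries the stereocentre. The forward step must join three alkynes per ring with cross-selectivity, place the oxygen-bearing carbon of each arm of 11 next to the acyl-bearing carbon of 23, do so twice on one molecule, and spare five ynol-type ethers.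

23 to 17 and 20. The bond between the ketone carbon and the alkyne carbon (the future C8) is cut. This separates the chiral acyl unit from the achiral tether and lets the stereocentre enter as a configurationally stable amide. The forward step needs a metalated ynol ether generated while a silyl ynol ether is present at the other end, a single addition to the acyl donor, and no enolisation.

20 to 18. The amide C–N bond is cut, which leads to the commercial acid. The forward step must activate the acid without racemisation.

17 to 16. The bond between the tertiary ether oxygen and the vinyl carbon is cut, with a chlorinated two-carbon alkene as the alkyne equivalent. This is the practical entry to an ynol ether of a tertiary alcohol and reduces the problem to a hydroxy siloxyalkyne. The forward step generates a potassium alkoxide that must not attack the silicon of the siloxyalkyne.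

16 to 13. The C(sp)–O bond of the siloxyalkyne, and with it the O–Si bond, is cut back to a terminal alkyne. The siloxyalkyne must be made before the ynol ether and the ynone, because neither would survive the strongly basic oxidation. The forward step must oxidise the acetylide and silylate the ynolate oxygen while leaving the tertiary alkoxide unsilylated.

13 to 12. One C–CH3 bond of the tertiary carbinol is cut, which leads to a commercial alkynyl ketone. The forward step is a plain carbonyl addition.

11 to 8. Both C(sp)–O bonds are cut in the same way as in 16. The two arms are identical, so one operation serves both. The forward step must convert two acetylides that flank an acidic C–H without isomerising the skipped diyne.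

8 to 7. The two terminal C–H bonds are traced back to C–Si bonds, which are needed to steer the preceding alkylation. The forward step must desilylate without base-induced propargyl–allenyl isomerisation.

7 to 4 and 5. The bond between the branching methine (the future bridge carbon) and the first CH2 of the side chain is cut. The whole side chain then comes from a commercial bromide and the diyne from a symmetric five-carbon unit. The forward step requires the delocalised anion of 4 to react at its central carbon.

4 to 1 and 2. The C(sp)–CH2 bond is cut, which gives two commercial silylated C2 and C3 alkynes. The forward step is a copper-catalysed propargylic substitution that must not deliver the allene.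

## Other disconnections considered

Alternative 1: The cut is at C4–C4a of each pyran ring, with O1–C2 opened and re-formed in the same cascade. It leads back to the bis-ether A2, in which the oxygen para to the bridge on each ring carries a 1,1-dimethylpropargyl group. Heating A2 should bring about, on each ring, an aromatic propargyl Claisen rearrangement, enolisation, a 1,5-hydrogen shift and a 6π oxa-electrocyclisation, giving the bis-chromene A1.
- In its favour: the cascade is thermal, reagent-free and well understood. The two ortho positions of each ether are equivalent, so the key step has no regiochemical question. No intermediate is as fragile as an ynol ether. On reliability of mechanism and ease of handling this alternative is the better of the two.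
- Against it here: A1 still lacks both acyl groups and has two C3=C4 double bonds. Hydrogenation and a late double Friedel–Crafts acylation at C8 with an α-chiral acyl donor must follow, under Lewis acids that threaten both the new stereocentres and the acid-labile diarylmethane. A2 itself needs the bridged bis-arene and a selective etherification of one of three phenols per ring.
- Comparison: the Claisen step closes two rings and forms two C–C bonds, against four rings and six C–C bonds for the cyclotrimerisation. It introduces the stereocentres afterwards under harsher conditions, whereas the chosen plan carries them in under neutral conditions. It needs about three operations after the key step against one; before the key step the two plans are roughly equal.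

Alternative 2: The cut is at C6–C7 and C8–C8a of each benzene ring. The bis(silyloxy diene) A4, whose halves are doubly O-silylated 3-acyl-δ-lactones (ketene acetal at C8a=C4a, enol ether at C5=C6), would add two molecules of the ethoxy ynone A5 in a Diels–Alder reaction and aromatise by loss of silanol to the 7,7'-diethyl ether A3.
- In its favour: the orientation of 1,3-dioxygenated dienes towards alkynones rests on a strong, well-established polarity match (nucleophilic C6 to the alkoxy-bearing C7). This is firmer ground than the unproven insertion regiochemistry of the chosen plan, and here the alternative is the better. The pyran oxygen is fixed beforehand as the lactone oxygen. A5 is a primary ynol ether and less prone to fragmentation than the tertiary ynol ether in 23.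
- Against it here: A4 carries the bulky branch on the reacting diene terminus C6, which should slow the cycloaddition. Ketene-acetal dienes are very moisture-sensitive. The carbon framework of A4 needs a multistep assembly. Two aryl ethyl ethers must be cleaved at the end under Lewis-acidic conditions that endanger the diarylmethane and the stereocentres.
- Comparison: two rings and four C–C bonds against four rings and six. Both plans carry the stereocentre on the alkyne partner, which is an equal point. Step economy is poorer through the precursor synthesis; the end game is one deprotection in each plan, the alternative's being the harsher.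

Alternative 3: The cut is at O1–C2 and C3–C4 of each pyran ring. The bis-Mannich base A7 has a dimethylaminomethyl group on C4a next to the free C8a hydroxyl, and the C5 oxygen is benzylated so that only the C8a oxygen can form the quinone methide. On heating, A7 would lose amine to give two o-quinone methides, which add 2-methylpropene A8 in an inverse-demand hetero-Diels–Alder reaction to give the dibenzyl ether A6.
- In its favour: the arene core with acyl groups and bridge comes from classical aromatic chemistry. The orientation of the alkene (oxygen to the tertiary carbon) is secure, a control element equal to or better than that of the chosen plan. A8 is cheap, and the final hydrogenolysis is as mild as a desilylation.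
- Against it here: o-quinone methides add to unactivated alkenes such as A8 only sluggishly, so dimerisation, trapping by neighbouring phenols or by the released amine, and thermal epimerisation α to the ketones are to be feared. A7 demands a long, regiocontrolled sequence on a fully substituted, differentially protected bis-arene.
- Comparison: two rings, two C–C and two C–O bonds against four rings and six C–C bonds. Mechanistically it is a known reaction type against an unproven one, and in this respect the alternative is the safer. In step economy the chosen route is shorter, because all substituents are written into three small alkynes.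

Key step: step 10

Remarks on the chemistry: atoms are numbered as in a chroman (O1, C2, C3, C4, C4a, C5 to C8, C8a) throughout. 11, 23 and 25 were checked atom by atom against 26 (two CH2 groups in the tether, four CH2 groups in the side chain, both ketone α-carbons R), and no correction of their skeletons was needed. Two design decisions concern the precursors. A double ester-to-ynolate homologation of a 2-alkylmalonic ester is not used for 11, because its acidic C–H would be removed by the lithium amide base and the resulting enolate would not accept the carbenoid; both siloxyalkynes are made by oxidation of lithium acetylides instead. The ketone of 23 comes from a Weinreb amide and not from the configurationally labile aldehyde. In the key step 11 is the limiting component and 23 is added slowly in excess.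

## Route

Step 1
Reactants: 1 ethynyltrimethylsilane; 2 3-bromo-1-(trimethylsilyl)prop-1-yne
Product: 4 1,5-bis(trimethylsilyl)penta-1,4-diyne, via alkynyl Grignard reagent 3 (not isolated)
Conditions: EtMgBr, THF, 0 °C to rt; then CuCl (5 mol %), 2, THF, 50 °C
Reagents that add atoms: none
Why: Deprotonation of 1 gives the alkynyl Grignard reagent, and copper-catalysed propargylic substitution at the CH2 of 2 forms the skipped diyne; the silyl group on the alkyne of 2 blocks the competing attack at the alkyne terminus that would give an allene.

Step 2
Reactants: 4 1,5-bis(trimethylsilyl)penta-1,4-diyne; 5 1-bromo-5-methylhexane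
Product: 7 3-(5-methylhexyl)-1,5-bis(trimethylsilyl)penta-1,4-diyne, via lithium pentadiynide 6 (not isolated)
Conditions: n-BuLi (1.0 equiv), THF, −78 °C; then 5, DMPU, −78 to 0 °C (4 in slight excess)
Reagents that add atoms: none
Why: The doubly propargylic CH2 is the most acidic site of 4, and the delocalised anion should be alkylated by the primary bromide at its central carbon because both termini are shielded by trimethylsilyl groups (alkylation of a silyl-capped propargylic anion); the slight excess of 4 limits double alkylation.

Step 3
Reactants: 7 3-(5-methylhexyl)-1,5-bis(trimethylsilyl)penta-1,4-diyne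
Product: 8 3-(5-methylhexyl)penta-1,4-diyne
Conditions: K2CO3 (0.2 equiv), MeOH–THF, 0 °C
Reagents that add atoms: none
Why: Catalytic methoxide cleaves the two alkynyl–silicon bonds (protodesilylation); low temperature and sub-stoichiometric base should keep the skipped diyne from isomerising to an allene.

Step 4
Reactants: 8 3-(5-methylhexyl)penta-1,4-diyne
Product: 11 3-(5-methylhexyl)-1,5-bis(triisopropylsilyloxy)penta-1,4-diyne, via dilithium bis-acetylide 9 (not isolated), via dilithium bis-ynolate 10 (not isolated)
Conditions: t-BuOOH (2.1 equiv), LiN(SiMe3)2 (4.2 equiv), THF, −78 to 0 °C; then i-Pr3SiOTf (2.2 equiv), −78 °C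
Reagents that add atoms: tert-butyl hydroperoxide, CC(C)(C)OO; triisopropylsilyl trifluoromethanesulfonate, CC(C)[Si](OS(=O)(=O)C(F)(F)F)(C(C)C)C(C)C
Why: Each lithium acetylide attacks the electrophilic oxygen of lithium tert-butyl peroxide with loss of tert-butoxide to give a lithium ynolate, which the bulky silyl triflate silylates on oxygen (acetylide-to-ynolate oxidation followed by O-silylation); the two arms of a skipped diyne cannot react with each other, so they should behave independently.

Step 5
Reactants: 12 hex-5-yn-2-one
Product: 13 2-methylhex-5-yn-2-ol
Conditions: MeMgBr (2.3 equiv), THF, 0 °C to rt; aqueous work-up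
Reagents that add atoms: methylmagnesium bromide, C[Mg]Br
Why: Grignard addition to the ketone; the first equivalent only deprotonates the terminal alkyne, which is restored on work-up.

Step 6
Reactants: 13 2-methylhex-5-yn-2-ol
Product: 16 2-methyl-6-(triisopropylsilyloxy)hex-5-yn-2-ol, via lithium alkoxide-acetylide 14 (not isolated), via lithium alkoxide-ynolate 15 (not isolated)
Conditions: t-BuOOH (1.05 equiv), LiN(SiMe3)2 (3.1 equiv), THF, −78 to 0 °C; then i-Pr3SiCl (1.1 equiv), −78 °C to rt; base-washed work-up
Reagents that add atoms: tert-butyl hydroperoxide, CC(C)(C)OO; chlorotriisopropylsilane, CC(C)[Si](Cl)(C(C)C)C(C)C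
Why: The same acetylide-to-ynolate oxidation as in step 4, with the hydroxyl masked in the flask as its lithium alkoxide; the bulky silyl chloride silylates the ynolate oxygen but not the hindered tertiary alkoxide, so the hydroxyl should emerge free, and base-washed handling avoids acid-triggered addition of that hydroxyl to the siloxyalkyne.

Step 7
Reactants: 16 2-methyl-6-(triisopropylsilyloxy)hex-5-yn-2-ol
Product: 17 ({5-[(E)-1,2-dichloroethenyloxy]-5-methylhex-1-yn-1-yl}oxy)triisopropylsilane
Conditions: KH (1.2 equiv), THF, 0 °C; then Cl2C=CHCl (1.1 equiv), −50 °C to rt
Reagents that add atoms: trichloroethylene, ClC=C(Cl)Cl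
Why: The potassium alkoxide eliminates HCl from trichloroethylene and then adds anti to the dichloroacetylene formed, which gives the (E)-1,2-dichlorovinyl ether even from tertiary alcohols; the triisopropylsilyl ynol ether is expected to resist the hindered alkoxide at these temperatures.

Step 8
Reactants: 18 (R)-2-methylbutanoic acid
Product: 20 (R)-N-methoxy-N,2-dimethylbutanamide, via acyl imidazole 19 (not isolated)
Conditions: 1,1'-carbonyldiimidazole, CH2Cl2, 0 °C to rt; then MeNH(OMe)·HCl, rt
Reagents that add atoms: N,O-dimethylhydroxylamine hydrochloride, CNOC.Cl
Why: Activation as the acyl imidazole and aminolysis give the Weinreb amide without any base strong enough to enolise the acyl derivative, so the (R) centre should be retained.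

Step 9
Reactants: 17 ({5-[(E)-1,2-dichloroethenyloxy]-5-methylhex-1-yn-1-yl}oxy)triisopropylsilane; 20 (R)-N-methoxy-N,2-dimethylbutanamide
Product: 23 (4R)-4-methyl-1-{[2-methyl-6-(triisopropylsilyloxy)hex-5-yn-2-yl]oxy}hex-1-yn-3-one, via lithium alkoxyacetylide 21 (not isolated), via lithium hemiaminal adduct 22 (not isolated)
Conditions: n-BuLi (2.05 equiv), THF, −78 to −40 °C; then 20, −78 to −30 °C; pH 7 buffer at −78 °C; quick filtration through neutral alumina, used at once
Reagents that add atoms: none
Why: Two equivalents of n-BuLi turn the dichlorovinyl ether into the lithium alkoxyacetylide (loss of HCl, then chlorine–lithium exchange), which adds once to the amide; the chelated adduct releases the ketone only on quench (Weinreb ketone synthesis), so over-addition and enolisation of the α-stereocentre should both be avoided. Elimination and exchange at −78 °C are expected to be much faster than attack of n-BuLi on the hindered Si–O bond.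

Step 10
Reactants: 11 3-(5-methylhexyl)-1,5-bis(triisopropylsilyloxy)penta-1,4-diyne; 23 (4R)-4-methyl-1-{[2-methyl-6-(triisopropylsilyloxy)hex-5-yn-2-yl]oxy}hex-1-yn-3-one (two equivalents react)
Product: 25 6,6'-(6-methylheptane-1,1-diyl)bis{2,2-dimethyl-8-[(2R)-2-methylbutanoyl]-5,7-bis(triisopropylsilyloxy)chroman}, via mono-cycloadduct 24 (not isolated)
Conditions: [Rh(cod)2]BF4 (20 mol %), 2,2'-bis(diphenylphosphino)biphenyl (BIPHEP, 20 mol %), activated with H2 then placed under Ar; 11, CH2Cl2, 4 Å MS, rt; 23 (2.6 equiv) added by syringe pump
Reagents that add atoms: none
Why: Proposed new method: monovalent rhodium should couple the two alkynes of 23 oxidatively (the electron-poor ynone and the electron-rich siloxyalkyne form a matched pair held together by the four-atom tether) to a trivalent rhodacyclopentadiene, which forms C4a–C8a and so closes the pyran ring as a six-membered ring by intramolecular coupling across O1–C2–C3–C4. One siloxyalkyne arm of 11 then inserts into a Rh–C bond and reductive elimination forms C5–C6 and C7–C8, closing the benzene ring by a formal [2+2+2] cycloaddition and returning monovalent rhodium; the same sequence on the remaining arm of 24 closes the second pyran and benzene rings. The closest known reaction type is the cationic rhodium–bisphosphine [2+2+2] cycloaddition of tethered 1,6- and 1,7-diynes with monoalkynes at room temperature, together with benzannulations in which siloxyalkynes deliver silyl-protected phenols; a union in which all three components are ynol-type ethers has not been shown. No stereocentre is created: the methine of 24 is stereogenic only in passing and becomes non-stereogenic in 25, and the (R) α-carbons are not touched under neutral, aprotic conditions at room temperature, which the tertiary ynol ether (prone to thermal retro-ene loss of alkene) also requires. Cross-selectivity over self-trimerisation of 23 is served by the tether, which makes the oxidative coupling within 23 intramolecular, by the 1,4-relationship of the arms of 11, which cannot couple with each other without forming a three-membered ring, and by the slow addition of 23. Regioselectivity demands that the oxygen-bearing carbon of each arm (C7) bonds to the acyl-bearing C8 and the alkyl-bearing carbon (C6) to the siloxy-bearing C5; the alternating polarisation of the three ynol-type units (each oxygen-bearing carbon electrophilic, each neighbour nucleophilic) matches this head-to-tail union and also avoids two adjacent silyloxy groups, but this preference is an expectation and not an established fact.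

Step 11
Reactants: 25 6,6'-(6-methylheptane-1,1-diyl)bis{2,2-dimethyl-8-[(2R)-2-methylbutanoyl]-5,7-bis(triisopropylsilyloxy)chroman}
Product: 26 6,6'-(6-methylheptane-1,1-diyl)bis{5,7-dihydroxy-2,2-dimethyl-8-[(2R)-2-methylbutanoyl]chroman} (target)
Conditions: Bu4NF (4.4 equiv), AcOH (4.4 equiv), THF, 0 °C to rt, under Ar
Reagents that add atoms: none
Why: Fluoride cleaves the four aryl silyl ethers (phenoxide leaving groups, the one ortho to each ketone being the most labile); buffering with acetic acid keeps the medium near neutral so that the ketone α-stereocentres should not be enolised, and no stereocentre is formed.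

## Compound list

1 | ethynyltrimethylsilane | C#C[Si](C)(C)C | starting material
2 | 3-bromo-1-(trimethylsilyl)prop-1-yne | C[Si](C)(C)C#CCBr | starting material
3 | [(trimethylsilyl)ethynyl]magnesium bromide | C[Si](C)(C)C#C[Mg]Br | intermediate
4 | 1,5-bis(trimethylsilyl)penta-1,4-diyne | C[Si](C)(C)C#CCC#C[Si](C)(C)C | intermediate
5 | 1-bromo-5-methylhexane | CC(C)CCCCBr | starting material
6 | lithium 1,5-bis(trimethylsilyl)penta-1,4-diyn-3-ide | [Li]C(C#C[Si](C)(C)C)C#C[Si](C)(C)C | intermediate
7 | 3-(5-methylhexyl)-1,5-bis(trimethylsilyl)penta-1,4-diyne | CC(C)CCCCC(C#C[Si](C)(C)C)C#C[Si](C)(C)C | intermediate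
8 | 3-(5-methylhexyl)penta-1,4-diyne | CC(C)CCCCC(C#C)C#C | intermediate
9 | dilithium bis-acetylide of 8 | CC(C)CCCCC(C#C[Li])C#C[Li] | intermediate
10 | dilithium 3-(5-methylhexyl)penta-1,4-diyne-1,5-bis(olate) (bis-ynolate) | CC(C)CCCCC(C#CO[Li])C#CO[Li] | intermediate
11 | 3-(5-methylhexyl)-1,5-bis(triisopropylsilyloxy)penta-1,4-diyne | CC(C)CCCCC(C#CO[Si](C(C)C)(C(C)C)C(C)C)C#CO[Si](C(C)C)(C(C)C)C(C)C | intermediate
12 | hex-5-yn-2-one | CC(=O)CCC#C | starting material
13 | 2-methylhex-5-yn-2-ol | CC(C)(O)CCC#C | intermediate
14 | dilithium salt of 13 (lithium alkoxide and lithium acetylide) | CC(C)(O[Li])CCC#C[Li] | intermediate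
15 | dilithium 5-methyl-5-oxidohex-1-yn-1-olate (lithium alkoxide and lithium ynolate) | CC(C)(O[Li])CCC#CO[Li] | intermediate
16 | 2-methyl-6-(triisopropylsilyloxy)hex-5-yn-2-ol | CC(C)(O)CCC#CO[Si](C(C)C)(C(C)C)C(C)C | intermediate
17 | ({5-[(E)-1,2-dichloroethenyloxy]-5-methylhex-1-yn-1-yl}oxy)triisopropylsilane | Cl/C=C(/Cl)OC(C)(C)CCC#CO[Si](C(C)C)(C(C)C)C(C)C | intermediate
18 | (R)-2-methylbutanoic acid | CC[C@@H](C)C(=O)O | starting material
19 | (R)-1-(1H-imidazol-1-yl)-2-methylbutan-1-one | CC[C@@H](C)C(=O)n1ccnc1 | intermediate
20 | (R)-N-methoxy-N,2-dimethylbutanamide | CC[C@@H](C)C(=O)N(C)OC | intermediate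
21 | lithium {[2-methyl-6-(triisopropylsilyloxy)hex-5-yn-2-yl]oxy}acetylide | [Li]C#COC(C)(C)CCC#CO[Si](C(C)C)(C(C)C)C(C)C | intermediate
22 | lithium N-methoxy-N-methyl hemiaminal adduct of 21 and 20 | CC[C@@H](C)C(O[Li])(N(C)OC)C#COC(C)(C)CCC#CO[Si](C(C)C)(C(C)C)C(C)C | intermediate
23 | (4R)-4-methyl-1-{[2-methyl-6-(triisopropylsilyloxy)hex-5-yn-2-yl]oxy}hex-1-yn-3-one | CC[C@@H](C)C(=O)C#COC(C)(C)CCC#CO[Si](C(C)C)(C(C)C)C(C)C | intermediate
24 | (2R)-1-{2,2-dimethyl-6-[8-methyl-1-(triisopropylsilyloxy)non-1-yn-3-yl]-5,7-bis(triisopropylsilyloxy)chroman-8-yl}-2-methylbutan-1-one (both epimers at the methine) | CC[C@@H](C)C(=O)c1c(O[Si](C(C)C)(C(C)C)C(C)C)c(C(CCCCC(C)C)C#CO[Si](C(C)C)(C(C)C)C(C)C)c(O[Si](C(C)C)(C(C)C)C(C)C)c2CCC(C)(C)Oc12 | intermediate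
25 | 6,6'-(6-methylheptane-1,1-diyl)bis{2,2-dimethyl-8-[(2R)-2-methylbutanoyl]-5,7-bis(triisopropylsilyloxy)chroman} | CC[C@@H](C)C(=O)c1c(O[Si](C(C)C)(C(C)C)C(C)C)c(C(CCCCC(C)C)c2c(O[Si](C(C)C)(C(C)C)C(C)C)c(C(=O)[C@H](C)CC)c3OC(C)(C)CCc3c2O[Si](C(C)C)(C(C)C)C(C)C)c(O[Si](C(C)C)(C(C)C)C(C)C)c2CCC(C)(C)Oc12 | intermediate
26 | 6,6'-(6-methylheptane-1,1-diyl)bis{5,7-dihydroxy-2,2-dimethyl-8-[(2R)-2-methylbutanoyl]chroman} | CC[C@@H](C)C(=O)c1c(O)c(C(CCCCC(C)C)c2c(O)c3c(c(C(=O)[C@H](C)CC)c2O)OC(C)(C)CC3)c(O)c2c1OC(C)(C)CC2 | target

## Step count and least certain steps

Total: 11 steps. Longest linear sequence: 6 steps (steps 5, 6, 7, 9, 10, 11 from 12; the sequence of steps 1, 2, 3, 4, 10, 11 from 1 is equally long).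

Step 10 (key step, the one that rests on a new method). Several things can go wrong:
- self-trimerisation of 23 may outrun the cross-reaction;
- the arm of 11 may insert with the reverse orientation;
- the reaction may stall after the first ring, because the remaining arm is shielded by the new hexasubstituted arene and its two silyloxy groups;
- traces of acid from the cationic catalyst may destroy the ynol ethers, and the tertiary ether may fragment by a retro-ene path if warming becomes necessary.

The fallback uses known aromatic chemistry; it sets out from 18 (with 5 as the source of the bridge) and returns to the route at 26. 18 is converted with oxalyl chloride into (R)-2-methylbutanoyl chloride F1. F1 acylates benzene-1,3,5-triol (AlCl3, low temperature, Friedel–Crafts acylation) to (R)-2-methyl-1-(2,4,6-trihydroxyphenyl)butan-1-one F2. Acid-catalysed C-prenylation and ring closure with 2-methylbut-3-en-2-ol (BF3·OEt2) gives the chroman (R)-1-(5,7-dihydroxy-2,2-dimethylchroman-8-yl)-2-methylbutan-1-one F3, which is taken on after separation from the regioisomer formed by closure onto the other phenol. 5 is turned through its Grignard reagent and N,N-dimethylformamide into 6-methylheptanal F4. Condensation of two equivalents of F3 with F4 under mild acid catalysis (hydroxyalkylation at the free C6, then alkylation of the second arene) gives 26 directly.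

Step 9. The acetylide must wait at −40 to −30 °C for the slow addition to the amide. During that time, cleavage of the Si–O bond of the siloxyalkyne by organolithium species, base-induced loss of configuration at the α-carbon, and hydration of the push–pull ynone on aqueous work-up are the likely failures. The fallback sets out from 17 and returns at 23. 21 is generated as before but quenched at once at −78 °C with Bu3SnCl to give the neutral, storable tributyl({[2-methyl-6-(triisopropylsilyloxy)hex-5-yn-2-yl]oxy}ethynyl)stannane F5. F5 is coupled with (R)-2-methylbutanoyl chloride F1 (from 18 as in the first fallback) under PdCl2(PPh3)2 catalysis (Stille acylation through zerovalent palladium) at room temperature without base or aqueous work-up, which should give 23.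

Step 4. Incomplete oxidation of the second acetylide (poorly soluble dianion, mixtures of mono- and bis-siloxy products) and base-induced propargyl–allenyl isomerisation at the doubly propargylic C–H during the 0 °C period are the likely failures. The fallback sets out from 7 and returns at 11, treating the arms one at a time.
- Partial methanolysis of 7 (K2CO3, MeOH, stopped near half conversion, 7 and 8 recycled) gives 3-(5-methylhexyl)-1-(trimethylsilyl)penta-1,4-diyne F6.
- Its single acetylide is oxidised and silylated as in step 4 to triisopropyl{[3-(5-methylhexyl)-5-(trimethylsilyl)penta-1,4-diyn-1-yl]oxy}silane F7.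
- Removal of the remaining trimethylsilyl group (K2CO3, MeOH, 0 °C, which the triisopropylsilyl ynol ether should tolerate) gives triisopropyl{[3-(5-methylhexyl)penta-1,4-diyn-1-yl]oxy}silane F8.
- A second oxidation–silylation gives 11.

Step 2. Alkylation of the ambident anion at a terminus (allene formation), double alkylation, and sluggish substitution of the primary bromide are the likely failures. The fallback reverses the polarity; it sets out from 3 (step 1) and 5 and returns at 7.
- Two equivalents of 3 add to ethyl formate to give 1,5-bis(trimethylsilyl)penta-1,4-diyn-3-ol F9.
- An Appel reaction (PPh3, CBr4) gives 3-bromo-1,5-bis(trimethylsilyl)penta-1,4-diyne F10.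
- 5 is converted with zinc dust into bromo(5-methylhexyl)zinc F11.
- Nickel-catalysed Negishi coupling of F10 with F11 (NiCl2·glyme, 2,2':6',2''-terpyridine, DMA, rt) should give 7.

## Further compounds

F1 | step 10 | (R)-2-methylbutanoyl chloride | CC[C@@H](C)C(=O)Cl
F2 | step 10 | (R)-2-methyl-1-(2,4,6-trihydroxyphenyl)butan-1-one | CC[C@@H](C)C(=O)c1c(O)cc(O)cc1O
F3 | step 10 | (R)-1-(5,7-dihydroxy-2,2-dimethylchroman-8-yl)-2-methylbutan-1-one | CC[C@@H](C)C(=O)c1c(O)cc(O)c2CCC(C)(C)Oc12
F4 | step 10 | 6-methylheptanal | CC(C)CCCCC=O
F5 | step 9 | tributyl({[2-methyl-6-(triisopropylsilyloxy)hex-5-yn-2-yl]oxy}ethynyl)stannane | CCCC[Sn](CCCC)(CCCC)C#COC(C)(C)CCC#CO[Si](C(C)C)(C(C)C)C(C)C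
F6 | step 4 | 3-(5-methylhexyl)-1-(trimethylsilyl)penta-1,4-diyne | CC(C)CCCCC(C#C)C#C[Si](C)(C)C
F7 | step 4 | triisopropyl{[3-(5-methylhexyl)-5-(trimethylsilyl)penta-1,4-diyn-1-yl]oxy}silane | CC(C)CCCCC(C#CO[Si](C(C)C)(C(C)C)C(C)C)C#C[Si](C)(C)C
F8 | step 4 | triisopropyl{[3-(5-methylhexyl)penta-1,4-diyn-1-yl]oxy}silane | CC(C)CCCCC(C#C)C#CO[Si](C(C)C)(C(C)C)C(C)C
F9 | step 2 | 1,5-bis(trimethylsilyl)penta-1,4-diyn-3-ol | C[Si](C)(C)C#CC(O)C#C[Si](C)(C)C
F10 | step 2 | 3-bromo-1,5-bis(trimethylsilyl)penta-1,4-diyne | C[Si](C)(C)C#CC(Br)C#C[Si](C)(C)C
F11 | step 2 | bromo(5-methylhexyl)zinc | CC(C)CCCC[Zn]Br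
A1 | alternative 1 | 6,6'-(6-methylheptane-1,1-diyl)bis(2,2-dimethyl-2H-chromene-5,7-diol) | CC(C)CCCCC(c1c(O)cc2OC(C)(C)C=Cc2c1O)c1c(O)cc2OC(C)(C)C=Cc2c1O
A2 | alternative 1 | 2,2'-(6-methylheptane-1,1-diyl)bis{5-[(2-methylbut-3-yn-2-yl)oxy]benzene-1,3-diol} | CC(C)CCCCC(c1c(O)cc(OC(C)(C)C#C)cc1O)c1c(O)cc(OC(C)(C)C#C)cc1O
A3 | alternative 2 | 7,7'-di-O-ethyl ether of 26 | CC[C@@H](C)C(=O)c1c(OCC)c(C(CCCCC(C)C)c2c(OCC)c(C(=O)[C@H](C)CC)c3OC(C)(C)CCc3c2O)c(O)c2CCC(C)(C)Oc12
A4 | alternative 2 | 1,5-bis[6,6-dimethyl-2-(trimethylsilyloxy)-5,6-dihydro-4H-pyran-3-yl]-3-(5-methylhexyl)-1,5-bis(trimethylsilyloxy)penta-1,4-diene | CC(C)CCCCC(C=C(O[Si](C)(C)C)C1=C(O[Si](C)(C)C)OC(C)(C)CC1)C=C(O[Si](C)(C)C)C1=C(O[Si](C)(C)C)OC(C)(C)CC1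
A5 | alternative 2 | (R)-1-ethoxy-4-methylhex-1-yn-3-one | CC[C@@H](C)C(=O)C#COCC
A6 | alternative 3 | 5,5'-di-O-benzyl ether of 26 | CC[C@@H](C)C(=O)c1c(O)c(C(CCCCC(C)C)c2c(O)c(C(=O)[C@H](C)CC)c3OC(C)(C)CCc3c2OCc2ccccc2)c(OCc2ccccc2)c2CCC(C)(C)Oc12
A7 | alternative 3 | bis-Mannich base: 6-methylheptane-1,1-diyl-bridged bis{4-benzyloxy-5-[(dimethylamino)methyl]-2,6-dihydroxy-3-[(2R)-2-methylbutanoyl]benzene}, bridge on the carbon between the benzyloxy and hydroxy groups | CC[C@@H](C)C(=O)c1c(O)c(C(CCCCC(C)C)c2c(O)c(C(=O)[C@H](C)CC)c(O)c(CN(C)C)c2OCc2ccccc2)c(OCc2ccccc2)c(CN(C)C)c1O
A8 | alternative 3 | 2-methylpropene | CC(C)=C
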